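## The problem

Compound 22 is a trans-fused hydroazulene: a cyclopentane (C1–C5) that shares the C1–C5 bond with a cycloheptene (C1, C5–C10). The atoms are numbered here as follows: C1 is the methyl-bearing ring-fusion carbon, C2 and C3 the cyclopentane methylenes, C4 the isopropyl carbinol, C5 the ring-fusion methine, C6 the carbon carrying the vanillate, C7 a methylene, C8 the methyl carbinol and C9=C10 the cis alkene, with C10 bonded to C1. The configuration is 1R,4R,5S,6S,8R: H-5, the isopropyl group, the C6 oxygen and the C8 hydroxyl lie on one face, and the C1 methyl, the C4 hydroxyl and the C8 methyl on the other. The all-carbon quaternary centre C1 has no neighbour from which it could be derived and must be set by a chiral catalyst. Once it exists it can direct C5 (new bond anti to the larger C1 substituent), and C5 can direct C6 (through a ring enolate) and C4 (attack trans to the C5 branch). C8, a tertiary allylic carbinol that is 1,3 to C6 and separated from C1 by the alkene, is the centre least easily relayed. The seven-membered ring has to be closed trans to the five-membered ring and with a cis C9=C10 bond. The fragile groups are the tertiary allylic C8 alcohol (ionisation, transposition), the tertiary C4 alcohol β to the C6 oxygen (dehydration, retro-aldol at the ketone stage), the free phenol and the aryl ester on a hindered secondary carbinol, so strong acid, strong base, hydride and hydrogenation are excluded late in the route. The enabling feature is that C1, C5 and C4 are three consecutive atoms of the five-membered ring with the substitution pattern of the β-carbon, α-carbon and carbonyl carbon of 3-methylcyclopent-2-en-1-one (10). The methyl group is already on C1, and the two bonds leaving the ring there, C1–C10 and C5–C6, are those made by a conjugate addition and an enolate aldol reaction.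

## Retrosynthesis

**Ester and phenol.** 22 is traced to its phenol silyl ether 21, and cutting the C6–O acyl bond gives triol 17 and the protected acid 20 (from vanillic acid 18 through silyl ester 19). This cut comes first because an aryl ester and a free phenol would not survive the organometallic steps that build the skeleton. C6–OH is the only secondary hydroxyl of 17, so the core needs no protecting group. 17 holds the full carbon skeleton and all five stereocentres. The forward steps must acylate a hindered secondary alcohol next to two tertiary ones and then free the phenol without harming the ester or the allylic alcohol.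

**C8–C9.** The seven-membered ring of 17 is opened at C8–C9 to give the iodo ketone 16. A cut at C6–C7 or C7–C8 would leave the tertiary carbinol to be made by a separate operation. The C8–C9 cut turns it into its carbonyl precursor and uses the cis alkene as a nucleophile whose geometry is fixed beforehand. 16 is monocyclic and has one stereocentre fewer. The forward reaction must add an alkenyl metal to a methyl ketone in the presence of two free hydroxyls, close a trans-fused seven-membered ring and select the ketone face that puts the C8 hydroxyl on the face of the C6 oxygen.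

**Functional groups at C6, C8 and C9.** No skeletal bond is cut between 16 and 14. The iodide of 16 comes from the trimethylsilyl group (15 from 14), the ketone from a dioxolane and the C6 hydroxyl from a triethylsilyl ether. A vinylsilane is preferred to an iodide or stannane carried from the start because it survives alane formation, copper catalysis and the organocerium reagent. The forward steps need ipso-substitution with retention of the Z geometry and a mild acid unmasking.

**C4–isopropyl.** Removing the isopropyl group from 14 gives ketone 13, the silyl ether of aldol 12. This bond is cut before the ring-forming bonds because the C4 carbonyl it reveals is the carbonyl of the enone. The forward reaction must add a branched nucleophile with β-hydrogens to a hindered, enolisable ketone from the face opposite the C5 branch. The C6 hydroxyl is silylated so that no alkoxide can start a retro-aldol cleavage.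

**C1–C10 and C5–C6 (key).** Both bonds of 12 are cut together, giving enone 10, alane 6 and aldehyde 9. Cutting them one at a time would require alkylating a 3,3-disubstituted cyclopentanone at C5, where base-mediated enolisation prefers C3. The double cut instead uses the enolate that the conjugate addition produces. Three stereocentres and seventeen carbons fall back to an achiral commercial enone and two small achiral reagents. The forward reaction has to create the quaternary C1 enantioselectively and trap the enolate as the anti aldol.

**Reagents.** Alane 6 comes from (Z)-bromide 4 by lithiation and transmetalation, 4 from bromoalkyne 2 by cis reduction, and 2 from ethynyltrimethylsilane (1). Aldehyde 9 comes from ester 8, the ketal of ethyl acetoacetate (7). These are functional-group changes only; the one demand is that the Z geometry of 4 is kept through 6.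

## Roads not taken

Alternative 1: The cut is C7–C8.

- **Forward step:** A2 carries a pinacol boronic ester on C7 and a secondary allylic carbamate on C8, and is treated with lithium 2,2,6,6-tetramethylpiperidide. The carbanion formed at C8 is captured by the boron atom of the same molecule, closing an eight-membered ring at the ate stage. C7 then shifts from boron to C8 with loss of the carbamate, which contracts the ring to the seven-membered carbocycle A1. Oxidation of the C–B bond with retention installs the C8 hydroxyl.
- **Merit:** C8 is made stereospecifically from a secondary carbinol that a reliable asymmetric reduction can supply. In this respect it is better than the chosen plan, where C8 depends on the facial preference of a ring closure.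
- **Weak points:** A lithiated allylic carbamate can be borylated at C10 as well as at C8, the allyl anion can lose the Z geometry, and A1 can undergo 1,3-boron shift. The ate complex must form through an eight-membered ring against oligomerisation, and complexation at a carbon that becomes fully substituted is often reversible. A2 already contains the five-membered ring with C1, C4, C5 and C6 set, so everything that step 6 does would still have to be done, and boron and carbamate added on top.
- **Comparison:** The chosen plan sets against the better C8 control a much shorter route and a second, mechanistically different ring closure held in reserve for C8.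

Alternative 2: The cuts are C7–C8 and C1–C5.

- **Forward step:** A5 is ionised by NaOCH2CF3 in CF3CH2OH to its oxyallyl form, which adds across the 2- and 5-positions of A4. Zn(Cu) in the same flask removes the chlorine atoms and gives the oxygen-bridged meso ketone A3.
- **Merit:** One flask from commodity chemicals delivers the seven-membered ring with the C1 methyl, the C8 methyl and oxygen, the C9=C10 alkene and a C6 carbonyl. For ring construction per step and for scale it is better than the chosen plan, which needs five further steps from 12 to reach the bicycle.
- **Weak points:** A3 is meso and must be desymmetrised to tell C5 from C7 and C1 from C8. At C1 the bridging oxygen has to be exchanged for C2 at a fully substituted allylic carbon with overall retention. The cyclopentane with the C4 carbinol must then be annulated onto C5 and C1, and the C8 hydroxyl appears only when the bridge is cut.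
- **Comparison:** The chosen plan starts from the five-membered ring, carries absolute configuration from its first skeletal step and never has to replace a C–O by a C–C bond at a quaternary centre.

Alternative 3: The cut is C6–C7.

- **Forward step:** In A7 the allylic C–Br bond of a (Z)-dienyl bromide is metalated by divalent chromium. The chromium is regenerated at a cathode from catalytic CrCl3 (DMF, Me3SiCl, sacrificial aluminium anode). Addition to the C6 aldehyde closes the ring to A6.
- **Merit:** Chromium is catalytic and the electrophile is an aldehyde. In both respects it is better than step 11 of the chosen plan, which uses several equivalents of CrCl2 and a methyl ketone.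
- **Weak points:** A6 carries C8 as an exocyclic methylene conjugated with C9=C10. Making the tertiary methyl carbinol from it requires Markovnikov hydration of one alkene of a diene with facial control. Radical hydration would pass through an allylic radical with oxygenation at C8 or C10, and epoxide routes meet allylic opening. C6 would be set in the ring closure and not by an aldol of defined geometry. A7 is an epimerisable α-branched aldehyde with a sensitive dienyl bromide, and its cyclopentane stereotriad must be made first.
- **Comparison:** The chosen plan sets against the cleaner chromium chemistry the fact that C6 and the oxidation level of C8 are in place before the ring is closed.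

Key step: step 6

Assumption: L*·H stands for a chiral sulfonate-bearing imidazolinium salt, for example 2-[trans-3-(2,6-diethylphenyl)-4,5-diphenyl-4,5-dihydro-1H-imidazol-3-ium-1-yl]benzenesulfonate; the antipode that gives the 3S quaternary carbon of 12 is to be found in a first screen, and the structures below are drawn for that outcome.

Step 1
Reactants: 1 ethynyltrimethylsilane
Product: 2 (bromoethynyl)trimethylsilane
Conditions: NBS (1.1 equiv), AgNO3 (10 mol %), acetone, rt
Reagents that add atoms: N-bromosuccinimide, O=C1CCC(=O)N1Br
Why: Silver-catalysed electrophilic bromination of a terminal alkyne through the silver acetylide; the medium is neutral, so the C–Si bond is not cleaved.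

Step 2
Reactants: 2 (bromoethynyl)trimethylsilane
Product: 4 (Z)-(2-bromoethenyl)trimethylsilane, via alkenylborane 3 (not isolated)
Conditions: Cy2BH (1.05 equiv, from BH3·SMe2 and cyclohexene), THF, 0 °C; then AcOH, 0 °C to rt
Reagents that add atoms: none
Why: Hydroboration–protonolysis of a 1-bromoalkyne: syn addition of H–B places boron on the bromine-bearing carbon, and protonolysis of the alkenyl C–B bond by AcOH proceeds with retention. The net result is cis addition of H2, hence the Z bromide.

Step 3
Reactants: 4 (Z)-(2-bromoethenyl)trimethylsilane
Product: 6 dimethyl[(Z)-2-(trimethylsilyl)ethenyl]aluminium, via alkenyllithium 5 (not isolated)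
Conditions: t-BuLi (2.0 equiv), Et2O/pentane, −78 °C; then Me2AlCl (1.0 equiv), −78 to −40 °C
Reagents that add atoms: dimethylaluminium chloride, C[Al](C)Cl
Why: Bromine–lithium exchange followed by lithium-to-aluminium transmetalation, both with retention at the sp2 carbon; the second equivalent of t-BuLi destroys the t-BuBr formed. The alane is kept as a cold solution and used directly in step 6.

Step 4
Reactants: 7 ethyl 3-oxobutanoate (ethyl acetoacetate)
Product: 8 ethyl (2-methyl-1,3-dioxolan-2-yl)acetate
Conditions: HOCH2CH2OH (1.5 equiv), p-TsOH·H2O (cat.), toluene, reflux, Dean–Stark trap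
Reagents that add atoms: ethane-1,2-diol, OCCO
Why: Acid-catalysed ketalisation with azeotropic removal of water; only the ketone carbonyl reacts and the ester is kept for step 5.

Step 5
Reactants: 8 ethyl (2-methyl-1,3-dioxolan-2-yl)acetate
Product: 9 (2-methyl-1,3-dioxolan-2-yl)acetaldehyde
Conditions: i-Bu2AlH (1.05 equiv), CH2Cl2, −78 °C; then MeOH, aq. potassium sodium tartrate
Reagents that add atoms: none
Why: Partial reduction of an ester by a dialkylaluminium hydride: the tetrahedral aluminium hemiacetal persists at −78 °C and releases the aldehyde only on work-up. 9 should be used promptly because β-ketal aldehydes eliminate and oligomerise on storage.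

Step 6
Reactants: 10 3-methylcyclopent-2-en-1-one; 6 dimethyl[(Z)-2-(trimethylsilyl)ethenyl]aluminium; 9 (2-methyl-1,3-dioxolan-2-yl)acetaldehyde
Product: 12 (2S,3S)-2-[(1S)-1-hydroxy-2-(2-methyl-1,3-dioxolan-2-yl)ethyl]-3-methyl-3-[(Z)-2-(trimethylsilyl)ethenyl]cyclopentan-1-one, via aluminium enolate 11 (not isolated)
Conditions: Cu(OTf)2 (5 mol %), carbene ligand L* (6 mol %, as its silver carbene from L*·H and Ag2O), 6 (1.3 equiv), THF, −78 to −50 °C; then 9 (2.0 equiv), −78 °C; aq. potassium sodium tartrate
Reagents that add atoms: none
Why: The reaction type relied on is the copper-catalysed enantioselective conjugate addition of an alkenylaluminium reagent to a 3-substituted cyclic enone with aldol capture of the aluminium enolate. Transmetalation from aluminium gives a carbene-bound alkenylcopper species that adds to the enone β-carbon through a trivalent copper intermediate and reductive elimination, forming C1–C10 with retention of the Z geometry, the sp2 group transferring in preference to the methyl groups on aluminium. The chiral carbene, whose sulfonate can bridge copper and aluminium and so fix the enone in the catalyst pocket, selects the enone face and sets C1. This event leaves the regiodefined dimethylaluminium enolate 11 (C4–C5), which base could not produce from the ketone because deprotonation would occur at C3. Aldehyde 9 then adds at C5 on the face opposite the folded (Z)-silylvinyl group, which is much larger than the methyl group on the same carbon, so that the new C5–C6 bond is cis to the methyl group. Because the ring enforces the E(O) enolate geometry, a closed six-membered chair transition state with the aldehyde substituent equatorial gives the anti aldol, that is the 5S,6S pair. No ring is closed; two skeletal bonds and three stereocentres are made. The step needs 1,4- over 1,2-addition (secured by copper), enantioface control (ligand) and anti-selective trapping (chair transition state at −78 °C, with the aldehyde in excess so that residual alane does not consume it).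

Step 7
Reactants: 12 (2S,3S)-2-[(1S)-1-hydroxy-2-(2-methyl-1,3-dioxolan-2-yl)ethyl]-3-methyl-3-[(Z)-2-(trimethylsilyl)ethenyl]cyclopentan-1-one
Product: 13 (2S,3S)-3-methyl-2-[(1S)-2-(2-methyl-1,3-dioxolan-2-yl)-1-(triethylsilyloxy)ethyl]-3-[(Z)-2-(trimethylsilyl)ethenyl]cyclopentan-1-one
Conditions: Et3SiCl (1.3 equiv), imidazole, DMF, 0 °C to rt
Reagents that add atoms: chlorotriethylsilane, CC[Si](Cl)(CC)CC
Why: Silylation of a secondary alcohol with a silyl chloride and imidazole. The silyl ether removes the acidic proton and so prevents retro-aldol cleavage and alkoxide-directed side reactions in step 8.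

Step 8
Reactants: 13 (2S,3S)-3-methyl-2-[(1S)-2-(2-methyl-1,3-dioxolan-2-yl)-1-(triethylsilyloxy)ethyl]-3-[(Z)-2-(trimethylsilyl)ethenyl]cyclopentan-1-one
Product: 14 (1R,2S,3S)-3-methyl-2-[(1S)-2-(2-methyl-1,3-dioxolan-2-yl)-1-(triethylsilyloxy)ethyl]-1-(propan-2-yl)-3-[(Z)-2-(trimethylsilyl)ethenyl]cyclopentan-1-ol
Conditions: i-PrMgCl (3 equiv), anhydrous CeCl3 (3 equiv), THF, −78 to −40 °C
Reagents that add atoms: isopropylmagnesium chloride, CC(C)[Mg]Cl
Why: 1,2-Addition of an organocerium reagent to a hindered enolisable ketone: the weakly basic, oxophilic isopropylcerium dichloride suppresses enolisation and β-hydride reduction. The reagent should approach C4 from the face opposite the adjacent C5 side chain and the C1 methyl group, which places the isopropyl group β and the hydroxyl α (4R).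

Step 9
Reactants: 14 (1R,2S,3S)-3-methyl-2-[(1S)-2-(2-methyl-1,3-dioxolan-2-yl)-1-(triethylsilyloxy)ethyl]-1-(propan-2-yl)-3-[(Z)-2-(trimethylsilyl)ethenyl]cyclopentan-1-ol
Product: 15 (1R,2S,3S)-3-[(Z)-2-iodoethenyl]-3-methyl-2-[(1S)-2-(2-methyl-1,3-dioxolan-2-yl)-1-(triethylsilyloxy)ethyl]-1-(propan-2-yl)cyclopentan-1-ol
Conditions: NIS (1.5 equiv), 2,6-lutidine, (CF3)2CHOH, 0 °C
Reagents that add atoms: N-iodosuccinimide, O=C1CCC(=O)N1I
Why: Electrophilic ipso-iododesilylation of a vinylsilane: iodonium transfer to C9 gives a β-silyl-stabilised cation that loses silicon to the solvent faster than it rotates, so the Z geometry should be retained. The tertiary C4 hydroxyl lies on the ring face opposite the alkene and cannot cyclise onto it.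

Step 10
Reactants: 15 (1R,2S,3S)-3-[(Z)-2-iodoethenyl]-3-methyl-2-[(1S)-2-(2-methyl-1,3-dioxolan-2-yl)-1-(triethylsilyloxy)ethyl]-1-(propan-2-yl)cyclopentan-1-ol
Product: 16 (4S)-4-hydroxy-4-[(1S,2R,5S)-2-hydroxy-5-[(Z)-2-iodoethenyl]-5-methyl-2-(propan-2-yl)cyclopentyl]butan-2-one
Conditions: 1 M aq. HCl, THF, 0 °C to rt
Reagents that add atoms: water, O
Why: Acid-catalysed hydrolysis of the dioxolane and of the triethylsilyl ether in one operation, kept cold and dilute because the tertiary C4 alcohol and the new β-hydroxy ketone are prone to dehydration. 16 may equilibrate with its six-membered hemiketal (C4–O onto C8), which reopens under the conditions of step 11.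

Step 11
Reactants: 16 (4S)-4-hydroxy-4-[(1S,2R,5S)-2-hydroxy-5-[(Z)-2-iodoethenyl]-5-methyl-2-(propan-2-yl)cyclopentyl]butan-2-one
Product: 17 (3R,3aS,4S,6R,8aR)-6,8a-dimethyl-3-(propan-2-yl)-1,2,3,3a,4,5,6,8a-octahydroazulene-3,4,6-triol
Conditions: CrCl2 (8 equiv), NiCl2 (5 mol %), degassed DMF, rt, 0.01 M
Reagents that add atoms: none
Why: Intramolecular Nozaki–Hiyama–Kishi reaction of an alkenyl iodide with a ketone: zerovalent nickel inserts into the C9–I bond, and transmetalation gives a trivalent alkenylchromium that tolerates the free hydroxyls and adds to the C8 carbonyl in a 7-exo-trig closure possible only for the Z isomer. The trans arrangement of the two arms on the five-membered ring should hold the forming cycloheptene in a chair with C7 on the β side. With the carbonyl oxygen syn to the departing chromium, the oxygen sits pseudo-equatorial, which places the C8 hydroxyl β and the methyl group α as required.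

Step 12
Reactants: 18 4-hydroxy-3-methoxybenzoic acid (vanillic acid)
Product: 20 4-[(tert-butyldimethylsilyl)oxy]-3-methoxybenzoic acid, via silyl ester 19 (not isolated)
Conditions: t-BuMe2SiCl (2.5 equiv), imidazole, DMF, rt; then AcOH/THF/H2O (3:1:1), rt
Reagents that add atoms: tert-butylchlorodimethylsilane, CC(C)(C)[Si](C)(C)Cl
Why: Exhaustive silylation of acid and phenol followed by selective hydrolysis of the silyl ester, which is far more labile than the aryl silyl ether; this is a standard protection of hydroxybenzoic acids.

Step 13
Reactants: 17 (3R,3aS,4S,6R,8aR)-6,8a-dimethyl-3-(propan-2-yl)-1,2,3,3a,4,5,6,8a-octahydroazulene-3,4,6-triol; 20 4-[(tert-butyldimethylsilyl)oxy]-3-methoxybenzoic acid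
Product: 21 (3R,3aS,4S,6R,8aR)-3,6-dihydroxy-6,8a-dimethyl-3-(propan-2-yl)-1,2,3,3a,4,5,6,8a-octahydroazulen-4-yl 4-[(tert-butyldimethylsilyl)oxy]-3-methoxybenzoate
Conditions: EDC·HCl (1.5 equiv), DMAP (0.5 equiv), CH2Cl2, rt
Reagents that add atoms: none
Why: Steglich esterification: the N-acylpyridinium derived from 20 acylates the only secondary hydroxyl (C6). The tertiary C4 and C8 hydroxyls are inert to carbodiimide/DMAP acylation at room temperature, and no stereocentre is touched.

Step 14
Reactants: 21 (3R,3aS,4S,6R,8aR)-3,6-dihydroxy-6,8a-dimethyl-3-(propan-2-yl)-1,2,3,3a,4,5,6,8a-octahydroazulen-4-yl 4-[(tert-butyldimethylsilyl)oxy]-3-methoxybenzoate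
Product: 22 (3R,3aS,4S,6R,8aR)-3,6-dihydroxy-6,8a-dimethyl-3-(propan-2-yl)-1,2,3,3a,4,5,6,8a-octahydroazulen-4-yl 4-hydroxy-3-methoxybenzoate
Conditions: Bu4NF (1.1 equiv), AcOH (1.1 equiv), THF, 0 °C
Reagents that add atoms: none
Why: Fluoride-mediated cleavage of an aryl silyl ether, buffered with AcOH so that the phenoxide is protonated at once. Under these conditions neither the ester nor the tertiary allylic alcohol should be affected.

## Compound list

1 | ethynyltrimethylsilane | C#C[Si](C)(C)C | starting material
2 | (bromoethynyl)trimethylsilane | BrC#C[Si](C)(C)C | intermediate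
3 | [(Z)-1-bromo-2-(trimethylsilyl)ethenyl]dicyclohexylborane (not isolated) | C[Si](C)(C)/C=C(\Br)B(C1CCCCC1)C1CCCCC1 | intermediate
4 | (Z)-(2-bromoethenyl)trimethylsilane | C[Si](C)(C)/C=C\Br | intermediate
5 | [(Z)-2-(trimethylsilyl)ethenyl]lithium (not isolated) | C[Si](C)(C)/C=C\[Li] | intermediate
6 | dimethyl[(Z)-2-(trimethylsilyl)ethenyl]aluminium | C[Si](C)(C)/C=C\[Al](C)C | intermediate
7 | ethyl 3-oxobutanoate (ethyl acetoacetate) | CCOC(=O)CC(C)=O | starting material
8 | ethyl (2-methyl-1,3-dioxolan-2-yl)acetate | CCOC(=O)CC1(C)OCCO1 | intermediate
9 | (2-methyl-1,3-dioxolan-2-yl)acetaldehyde | CC1(CC=O)OCCO1 | intermediate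
10 | 3-methylcyclopent-2-en-1-one | CC1=CC(=O)CC1 | starting material
11 | dimethylaluminium (3S)-3-methyl-3-[(Z)-2-(trimethylsilyl)ethenyl]cyclopent-1-en-1-olate (not isolated) | C[Si](C)(C)/C=C\[C@@]1(C)CCC(O[Al](C)C)=C1 | intermediate
12 | (2S,3S)-2-[(1S)-1-hydroxy-2-(2-methyl-1,3-dioxolan-2-yl)ethyl]-3-methyl-3-[(Z)-2-(trimethylsilyl)ethenyl]cyclopentan-1-one | C[Si](C)(C)/C=C\[C@@]1(C)CCC(=O)[C@@H]1[C@@H](O)CC2(C)OCCO2 | intermediate
13 | (2S,3S)-3-methyl-2-[(1S)-2-(2-methyl-1,3-dioxolan-2-yl)-1-(triethylsilyloxy)ethyl]-3-[(Z)-2-(trimethylsilyl)ethenyl]cyclopentan-1-one | C[Si](C)(C)/C=C\[C@@]1(C)CCC(=O)[C@@H]1[C@@H](O[Si](CC)(CC)CC)CC2(C)OCCO2 | intermediate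
14 | (1R,2S,3S)-3-methyl-2-[(1S)-2-(2-methyl-1,3-dioxolan-2-yl)-1-(triethylsilyloxy)ethyl]-1-(propan-2-yl)-3-[(Z)-2-(trimethylsilyl)ethenyl]cyclopentan-1-ol | C[Si](C)(C)/C=C\[C@@]1(C)CC[C@@](O)(C(C)C)[C@@H]1[C@@H](O[Si](CC)(CC)CC)CC2(C)OCCO2 | intermediate
15 | (1R,2S,3S)-3-[(Z)-2-iodoethenyl]-3-methyl-2-[(1S)-2-(2-methyl-1,3-dioxolan-2-yl)-1-(triethylsilyloxy)ethyl]-1-(propan-2-yl)cyclopentan-1-ol | I/C=C\[C@@]1(C)CC[C@@](O)(C(C)C)[C@@H]1[C@@H](O[Si](CC)(CC)CC)CC2(C)OCCO2 | intermediate
16 | (4S)-4-hydroxy-4-[(1S,2R,5S)-2-hydroxy-5-[(Z)-2-iodoethenyl]-5-methyl-2-(propan-2-yl)cyclopentyl]butan-2-one | I/C=C\[C@@]1(C)CC[C@@](O)(C(C)C)[C@@H]1[C@@H](O)CC(C)=O | intermediate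
17 | (3R,3aS,4S,6R,8aR)-6,8a-dimethyl-3-(propan-2-yl)-1,2,3,3a,4,5,6,8a-octahydroazulene-3,4,6-triol | O[C@H]2C[C@@](C)(O)C=C[C@@]3(C)CC[C@@](O)(C(C)C)[C@H]23 | intermediate
18 | 4-hydroxy-3-methoxybenzoic acid (vanillic acid) | COc1cc(C(=O)O)ccc1O | starting material
19 | tert-butyldimethylsilyl 4-[(tert-butyldimethylsilyl)oxy]-3-methoxybenzoate (not isolated) | COc1cc(C(=O)O[Si](C)(C)C(C)(C)C)ccc1O[Si](C)(C)C(C)(C)C | intermediate
20 | 4-[(tert-butyldimethylsilyl)oxy]-3-methoxybenzoic acid | COc1cc(C(=O)O)ccc1O[Si](C)(C)C(C)(C)C | intermediate
21 | (3R,3aS,4S,6R,8aR)-3,6-dihydroxy-6,8a-dimethyl-3-(propan-2-yl)-1,2,3,3a,4,5,6,8a-octahydroazulen-4-yl 4-[(tert-butyldimethylsilyl)oxy]-3-methoxybenzoate | COc1cc(C(=O)O[C@H]2C[C@@](C)(O)C=C[C@@]3(C)CC[C@@](O)(C(C)C)[C@H]23)ccc1O[Si](C)(C)C(C)(C)C | intermediate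
22 | (3R,3aS,4S,6R,8aR)-3,6-dihydroxy-6,8a-dimethyl-3-(propan-2-yl)-1,2,3,3a,4,5,6,8a-octahydroazulen-4-yl 4-hydroxy-3-methoxybenzoate | COc1cc(C(=O)O[C@H]2C[C@@](C)(O)C=C[C@@]3(C)CC[C@@](O)(C(C)C)[C@H]23)ccc1O | target

## Step count and risks

Total step count: 14. Longest linear sequence: 11 steps (steps 1, 2, 3, 6, 7, 8, 9, 10, 11, 13 and 14, from ethynyltrimethylsilane 1).

**Step 6 (key step).** The hindered (Z)-β-silylalkenyl group may transfer sluggishly or with eroded enantioface selection; this would first be met by ligand choice. The more probable failure is poor simple diastereoselection in the aldol capture. An aluminium enolate can react through a loose transition state, and residual alane or Lewis-acidic aluminium can degrade the β-ketal aldehyde. The fallback separates the two events, sets out from 10 and 6 and returns at 12. The conjugate addition is run as before and enolate 11 is quenched with Me3SiOTf to give the trimethylsilyl enol ether F1. F1 keeps the enolate regiochemistry and allows the enantiomeric purity at C1 to be checked before the aldehyde is committed. Silicon–boron exchange of F1 with Bu2BOTf in CH2Cl2 gives the dibutylboron enolate F2. Its short B–O bonds enforce a tight chair transition state with 9 at −78 °C, and a non-oxidative work-up returns 12.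

**Step 11.** Ketones are poor electrophiles for alkenylchromium species, so protodeiodination may outrun ring closure. Facial selection at C8 also rests on a conformational argument and may be low. The fallback changes the metal and the transition state, sets out from 16 and returns at 17. Both hydroxyls of 16 are silylated with N-(trimethylsilyl)imidazole to give the bis(trimethylsilyl) ether F5. Iodine–lithium exchange with n-BuLi in THF at −78 °C then generates an alkenyllithium that adds to the ketone in an anionic cyclisation, giving the bicyclic bis(silyl) ether F6. K2CO3 in MeOH removes both silyl groups to give 17. The lithium alkoxide transition state, without free hydroxyls, also offers a second, independent facial bias at C8.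

**Step 8.** β-Hydride transfer from the isopropyl reagent (reduction of the ketone), enolisation, or attack on the wrong face under the influence of the silylvinyl group may compete with the desired addition. The fallback sets out from 13 and returns at 14. 2-Propenylmagnesium bromide with CeCl3 has no sp3 β-hydrogen and is flatter, and should give the isopropenyl carbinol F3. Hydrogenation of F3 with H2 and [Ir(cod)(PCy3)(py)]PF6 in CH2Cl2, directed by the adjacent tertiary hydroxyl, saturates only the 1,1-disubstituted alkene. The hindered vinylsilane lies on the opposite ring face from the hydroxyl and should be left.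

**Step 10.** Acid may dehydrate the β-hydroxy ketone or ionise the tertiary C4 alcohol while the ketal is being hydrolysed. The fallback uses two neutral stages in place of one acidic operation, sets out from 15 and returns at 16. Bu4NF buffered with AcOH removes the triethylsilyl group to give the diol ketal F4. Ketal exchange with acetone catalysed by PdCl2(MeCN)2 at rt then releases the ketone without a Brønsted acid.

## Further compounds

F1 | step 6 | trimethyl({(3S)-3-methyl-3-[(Z)-2-(trimethylsilyl)ethenyl]cyclopent-1-en-1-yl}oxy)silane | C[Si](C)(C)/C=C\[C@@]1(C)CCC(O[Si](C)(C)C)=C1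
F2 | step 6 | dibutyl({(3S)-3-methyl-3-[(Z)-2-(trimethylsilyl)ethenyl]cyclopent-1-en-1-yl}oxy)borane | C[Si](C)(C)/C=C\[C@@]1(C)CCC(OB(CCCC)CCCC)=C1
F3 | step 8 | (1S,2S,3S)-3-methyl-2-[(1S)-2-(2-methyl-1,3-dioxolan-2-yl)-1-(triethylsilyloxy)ethyl]-1-(prop-1-en-2-yl)-3-[(Z)-2-(trimethylsilyl)ethenyl]cyclopentan-1-ol | C[Si](C)(C)/C=C\[C@@]1(C)CC[C@@](O)(C(C)=C)[C@@H]1[C@@H](O[Si](CC)(CC)CC)CC2(C)OCCO2
F4 | step 10 | (1R,2S,3S)-2-[(1S)-1-hydroxy-2-(2-methyl-1,3-dioxolan-2-yl)ethyl]-3-[(Z)-2-iodoethenyl]-3-methyl-1-(propan-2-yl)cyclopentan-1-ol | I/C=C\[C@@]1(C)CC[C@@](O)(C(C)C)[C@@H]1[C@@H](O)CC2(C)OCCO2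
F5 | step 11 | (4S)-4-[(1S,2R,5S)-5-[(Z)-2-iodoethenyl]-5-methyl-2-(propan-2-yl)-2-(trimethylsilyloxy)cyclopentyl]-4-(trimethylsilyloxy)butan-2-one | I/C=C\[C@@]1(C)CC[C@@](O[Si](C)(C)C)(C(C)C)[C@@H]1[C@@H](O[Si](C)(C)C)CC(C)=O
F6 | step 11 | (3R,3aS,4S,6R,8aR)-6,8a-dimethyl-3-(propan-2-yl)-3,4-bis(trimethylsilyloxy)-1,2,3,3a,4,5,6,8a-octahydroazulen-6-ol | C[Si](C)(C)O[C@H]2C[C@@](C)(O)C=C[C@@]3(C)CC[C@@](O[Si](C)(C)C)(C(C)C)[C@H]23
A1 | alternative 1 | hydroazulene with a pinacol boronic ester on C8 in place of the hydroxyl, C6 triethylsilyl ether and C4 tert-butyldimethylsilyl ether | CC[Si](CC)(CC)O[C@H]2C[C@@](C)(B4OC(C)(C)C(C)(C)O4)C=C[C@@]3(C)CC[C@@](O[Si](C)(C)C(C)(C)C)(C(C)C)[C@H]23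
A2 | alternative 1 | open-chain precursor: cyclopentane of 14 with C4 tert-butyldimethylsilyl ether, C6 triethylsilyl ether, C7 pinacol boronic ester and a (Z)-alkenyl chain ending in the (S)-configured C8 N,N-diisopropylcarbamate | C[C@H](OC(=O)N(C(C)C)C(C)C)/C=C\[C@@]1(C)CC[C@@](O[Si](C)(C)C(C)(C)C)(C(C)C)[C@@H]1[C@@H](O[Si](CC)(CC)CC)CB2OC(C)(C)C(C)(C)O2
A3 | alternative 2 | meso-1,5-dimethyl-8-oxabicyclo[3.2.1]oct-6-en-3-one | C[C@]12CC(=O)C[C@](C)(O1)C=C2
A4 | alternative 2 | 2,5-dimethylfuran | Cc1ccc(C)o1
A5 | alternative 2 | 1,1,3-trichloropropan-2-one | ClCC(=O)C(Cl)Cl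
A6 | alternative 3 | (3R,3aS,4S,8aR)-8a-methyl-6-methylidene-3-(propan-2-yl)-1,2,3,3a,4,5,6,8a-octahydroazulene-3,4-diol | O[C@H]2CC(=C)C=C[C@@]3(C)CC[C@@](O)(C(C)C)[C@H]23
A7 | alternative 3 | 5-[(1Z)-4-bromo-3-methylidenebut-1-en-1-yl]-2-hydroxy-5-methyl-2-(propan-2-yl)cyclopentane-1-carbaldehyde with the ring configuration of 16 | BrCC(=C)/C=C\[C@@]1(C)CC[C@@](O)(C(C)C)[C@@H]1C=O
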